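(The data are simulated for an exercise; noise was put on by code.)

- The bench chemist in me read maple, the flask asked about, by the usual rule: a yield curve that goes flat is read as a dying catalyst. With the substrate level steady and the catalyst dying by first-order decay, the curve is one exponential, so initial slope times half-time over plateau comes to 0.693.

| flask | starting material | second substrate | free enzyme | temperature | remark | time |
|---|---|---|---|---|---|---|
| maple | 0.10 M | 0.10 M | 0.55 µM | 20 °C | the very flask that is asked about, followed so far |  |
| cedar | 0.10 M | 0.067 M | 0.55 µM | 20 °C | run made earlier |  |
| flask | 0.10 M | 0.100 M | 0.55 µM | 20 °C |  | 6.0 h |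

| maple: time / min | maple: target / % | cedar: time / min | cedar: target / % |
|---|---|---|---|
| 12.0 | 11.5 | 1.50 | 3.4 |
| 30.0 | 17.3 | 4.00 | 6.9 |
| 60.0 | 21.4 | 8.00 | 9.9 |
| 90.0 | 22.7 | 12.0 | 12.9 |
| 120 | 21.5 | 15.0 | 13.6 |
| 180 | 21.9 | 20.0 | 15.5 |
| 240 | 21.8 | 30.0 | 18.4 |

(standard deviation of a reading: 0.5 percentage points)

- eta: at 6.0 h add free enzyme, 100% of the amount charged, then wait 12 h
- zeta: at 6.0 h raise the temperature by 25 K, then wait 12 h
- delta: change nothing and wait 12 h more
- alpha: at 6.0 h take out 90% of the target then present, then wait 12 h

- percent here means starting material units held: one side product or resting dimer counts as two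
- target taken out counts as made
- on the list of suspects stand: starting material + free enzyme <-> complex A; free enzyme -> unfolded enzyme; 2 complex A <-> resting dimer; second substrate + free enzyme <-> complex B; starting material + target -> side product; complex A -> free enzyme + target; complex B -> free enzyme + second product
- the earlier runs do not show what temperature does; that part of a forecast is a guess
- additions bring no volume worth counting

- target, in percent of the starting material first charged, at 6.0 h
- what to do for the largest gain in target; "none" if nothing gains more than 2 percentage points (eta / zeta / delta / alpha / none)
- target present, with what was taken out counted in, in percent of the starting material first charged, after zeta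
- target present, with what was taken out counted in, in percent of the starting material first charged, after alpha

- I applied the rule honestly. Maple averaged 22.0% on its flat stretch and stood at half of that at 12.0 min, so that reading gave the half-time.
- I took the initial slope from cedar's first reading and scaled it to maple by the two readings at 12.0 min. The ratio came to 1.10, a reading with scatter, but larger than the rule allows. There the rule stopped working: maple bent sooner than one dying catalyst gives.
- My own reckoning went to the suspect starting material + target -> side product, which, at a given level of starting material, loses target faster the more target stands. I read the plateau as 0.0220 M, the holding level h: the target concentration at which target is made as fast as it is lost.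
- Then I asked for the end state. The charge exceeded h by a factor of 4.55, so target could reach h while the remaining starting material went on to side product. On that reckoning maple's flat stretch needed no loss of enzyme. I committed to target near 22.0%, side product near 78.0%, and none as best.
- The forecast agreed with me on the level but differed on best: now 21.9%, best eta, zeta 21.6%, alpha 21.9%, on the ground “The plateau therefore points to enzyme death”.
- The flask gave 22.2% at 6.0 h, 22.2% after zeta, 22.2% after alpha, and none as best: eta gained 0 percentage points, zeta 0 points, delta 0 points, alpha 0 points.

    starting material + free enzyme ⇌ complex A (K = 7.90 M⁻¹, k = 62000 M⁻¹ s⁻¹, Ea = 20.0 kJ mol⁻¹, ΔH = −12.0 kJ mol⁻¹)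
    free enzyme → unfolded enzyme (k = 4.90 × 10⁻⁶ s⁻¹, Ea = 269 kJ mol⁻¹)
    2 complex A ⇌ resting dimer, settled at all times (K = 1.60 × 10⁶ M⁻¹, ΔH = −23.0 kJ mol⁻¹)
    second substrate + free enzyme ⇌ complex B (K = 5.30 M⁻¹, k = 1.80 × 10⁵ M⁻¹ s⁻¹, Ea = 14.0 kJ mol⁻¹, ΔH = −19.0 kJ mol⁻¹)
    starting material + target → side product (k = 0.0230 M⁻¹ s⁻¹, Ea = 62.0 kJ mol⁻¹)
    complex A → free enzyme + target (k = 200 s⁻¹, Ea = 62.0 kJ mol⁻¹)
    complex B → free enzyme + second product (k = 210 s⁻¹, Ea = 64.0 kJ mol⁻¹)
    (constants at 20 °C)

- The flask's target had come to rest by 360 min: starting material, the limiting reagent, stood at 0%, and side product at 77.8% of a charge 4.55 times h. Ten times the time left target at 22.2%. It moved the catalyst instead: of the catalyst charged, free enzyme fell from 90.7% to 35.0% and unfolded enzyme rose from 9.33% to 65.0%. A neighbour flask charged 0.025 M of starting material, just 1.14 times h, and its target ended under h, at 0.0139 M, which is 55.8% of its charge.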